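Ring C is disconnected at O1–C8a and C4–C4a, so that one aryne annulation joins ring A to a pre-formed chiral C2–C3–C4 unit. The key step exploits the fact that C8a (which carries O1) and C4a (which carries C4) are neighbouring carbons of ring A, with the C5 methoxy group beside C4a and only C8–H beside C8a: the pattern of a 3-methoxyaryne. Fluoride unmasks the aryne from a prenylated dimethoxy 2-silylaryl triflate and the alkoxide from the silyl ether of an (S)-β-hydroxy ester; O-attack at C8a and acylation by C4a close ring C in one operation. The C4 ketone is then removed in two steps.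

Key step: step 9

Remark: prenyl means 3-methylbut-2-en-1-yl and flavonoid numbering (O1, C2–C4, C4a, C5–C8, C8a; rings A, B, C) is used. The carbinol carbon has the priorities O > aryl > CH2 in the hydroxy ester, the flavanone and the flavan, so it is S in all three. The hydroxyl enters the annulation as its trimethylsilyl ether, because a free O–H would protonate the C4a carbanion and stop at O-arylation. With silicon in excess over fluoride, the methoxide expelled on ring closure should end as MeOSiMe3 and not open ring C.

Step 1
Reactants: 1 3,5-dimethoxyphenol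
Product: 2 (3,5-dimethoxyphenoxy)triisopropylsilane
Conditions: iPr3SiCl, imidazole, DMF, rt
Reagents that add atoms: triisopropylsilyl chloride, CC(C)[Si](Cl)(C(C)C)C(C)C
Why: O-Silylation of a phenol is routine, and the bulky triisopropylsilyl ether is a non-directing, shielding group that leaves the next deprotonation to the two methoxy groups.

Step 2
Reactants: 2 (3,5-dimethoxyphenoxy)triisopropylsilane; 3 prenyl bromide (1-bromo-3-methylbut-2-ene)
Product: 5 [3,5-dimethoxy-4-(3-methylbut-2-en-1-yl)phenoxy]triisopropylsilane, via aryllithium 4 (not isolated)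
Conditions: n-BuLi, THF, 0 °C to rt; then CuBr·SMe2 (10 mol %), 3, −78 °C to rt
Reagents that add atoms: none
Why: Directed ortho metalation removes the proton between the two methoxy groups, which is the most acidic ring proton and lies remote from the shielding silyl ether, and copper-catalysed SN2 allylation of aryllithium 4 at the primary carbon of the allylic bromide gives the linear prenyl arene.

Step 3
Reactants: 5 [3,5-dimethoxy-4-(3-methylbut-2-en-1-yl)phenoxy]triisopropylsilane
Product: 6 3,5-dimethoxy-4-(3-methylbut-2-en-1-yl)phenol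
Conditions: Bu4NF, AcOH, THF, 0 °C to rt
Reagents that add atoms: none
Why: Buffered fluoride cleavage of an aryl silyl ether (desilylation) is fast and leaves the methyl ethers and the alkene untouched.

Step 4
Reactants: 6 3,5-dimethoxy-4-(3-methylbut-2-en-1-yl)phenol
Product: 7 3,5-dimethoxy-4-(3-methylbut-2-en-1-yl)phenyl N-isopropylcarbamate
Conditions: iPrNCO, Et3N (cat.), CH2Cl2, rt
Reagents that add atoms: isopropyl isocyanate, CC(C)N=C=O
Why: Amine-catalysed addition of a phenol to an isocyanate (carbamoylation) installs a strong ortho-directing group that can later be removed with mild base.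

Step 5
Reactants: 7 3,5-dimethoxy-4-(3-methylbut-2-en-1-yl)phenyl N-isopropylcarbamate
Product: 11 3,5-dimethoxy-4-(3-methylbut-2-en-1-yl)-2-(trimethylsilyl)phenyl N-isopropylcarbamate, via N-silyl carbamate 8 (not isolated), via aryllithium 9 (not isolated), via disilyl carbamate 10 (not isolated)
Conditions: tBuMe2SiOTf (1.1 equiv), TMEDA, Et2O, 0 °C to rt; n-BuLi (2.2 equiv), TMEDA, −78 °C; Me3SiCl, −78 °C to rt; cold aq. citric acid
Reagents that add atoms: chlorotrimethylsilane, C[Si](C)(C)Cl
Why: Directed ortho metalation of the N-silylated carbamate 8 takes place at the ring carbon flanked by the carbamate and a methoxy group (the two such positions are equivalent by symmetry), Me3SiCl traps aryllithium 9, and the labile N–Si bond of 10 is hydrolysed on work-up.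

Step 6
Reactants: 11 3,5-dimethoxy-4-(3-methylbut-2-en-1-yl)-2-(trimethylsilyl)phenyl N-isopropylcarbamate
Product: 13 3,5-dimethoxy-4-(3-methylbut-2-en-1-yl)-2-(trimethylsilyl)phenyl trifluoromethanesulfonate, via silyl phenol 12 (not isolated)
Conditions: DBU, Et2NH, MeCN, 40 °C; then PhN(SO2CF3)2, rt
Reagents that add atoms: N-phenylbis(trifluoromethanesulfonimide), O=S(=O)(N(c1ccccc1)S(=O)(=O)C(F)(F)F)C(F)(F)F
Why: Base-induced E1cB cleavage of the N-monoalkyl carbamate (the isocyanate is trapped by diethylamine) gives the phenoxide of 12, which is O-triflated in the same flask under non-acidic conditions that spare the electron-rich aryl–silicon bond.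

Step 7
Reactants: 14 methyl 3-(4-methoxyphenyl)-3-oxopropanoate
Product: 15 methyl (S)-3-hydroxy-3-(4-methoxyphenyl)propanoate
Conditions: H2 (10 atm), RuCl2[(R)-BINAP] (0.5 mol %), MeOH, 50 °C
Reagents that add atoms: none
Why: Noyori asymmetric hydrogenation of a β-keto ester, in which the ester-chelated ketone is reduced on the face set by the (R)-BINAP ligand, which for an aryl keto ester corresponds to the S carbinol.

Step 8
Reactants: 15 methyl (S)-3-hydroxy-3-(4-methoxyphenyl)propanoate
Product: 16 methyl (S)-3-(4-methoxyphenyl)-3-(trimethylsilyloxy)propanoate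
Conditions: Me3SiCl, imidazole, CH2Cl2, 0 °C; filtration through basic alumina
Reagents that add atoms: chlorotrimethylsilane, C[Si](C)(C)Cl
Why: Routine O-silylation of a secondary alcohol removes the only O–H proton from the annulation partner without touching any bond to the stereocentre.

Step 9
Reactants: 13 3,5-dimethoxy-4-(3-methylbut-2-en-1-yl)-2-(trimethylsilyl)phenyl trifluoromethanesulfonate; 16 methyl (S)-3-(4-methoxyphenyl)-3-(trimethylsilyloxy)propanoate
Product: 18 (S)-5,7-dimethoxy-2-(4-methoxyphenyl)-6-(3-methylbut-2-en-1-yl)chroman-4-one, via aryne 17 (not isolated)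
Conditions: 13 (1.3 equiv), 16 (1.0 equiv), CsF (1.1 equiv), 18-crown-6 (1.1 equiv), THF, 0 °C to rt; then pH 7 phosphate buffer
Reagents that add atoms: none
Why: Proposed new method: fluoride removes Me3Si from 13 to release aryne 17 (triple bond C4a–C8a) and from 16 to release the secondary alkoxide; the alkoxide oxygen adds to C8a, the carbanion left at C4a attacks the ester carbon, and the tetrahedral intermediate expels methoxide, which is captured by silicon as MeOSiMe3 because 13 is kept in excess over fluoride. The closest known reaction types are the fluoride-mediated annulation of arynes with methyl salicylates to xanthones, the O-arylation of aliphatic alcohols by arynes, and the Parham-type closure of ortho-metalated aryl ethers onto esters or amides to chroman-4-ones; an aliphatic β-silyloxy ester has not been shown as the annulation partner. Ring C is closed by 6-exo-trig acylation at C4 after intermolecular formation of the O1–C8a bond. No stereocentre is formed: C2 is the carbinol carbon of 16 and none of its four bonds is made or broken, so its S configuration is carried over. The step needs O-attack at C8a and not at C4a, which the C5 methoxy group secures by inductively polarising the aryne so that C8a is the more electrophilic terminus and the negative charge builds up at C4a beside the C5–O bond; 13 exists as a single isomer, so only one aryne can form. It also needs acylation to outrun protonation of C4a, which the absence of any O–H group and the aprotic medium are meant to ensure.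

Step 10
Reactants: 18 (S)-5,7-dimethoxy-2-(4-methoxyphenyl)-6-(3-methylbut-2-en-1-yl)chroman-4-one
Product: 19 (2S,4S)-5,7-dimethoxy-2-(4-methoxyphenyl)-6-(3-methylbut-2-en-1-yl)chroman-4-ol
Conditions: NaBH4, THF/MeOH, 0 °C
Reagents that add atoms: none
Why: Borohydride 1,2-reduction of the aryl ketone, with hydride expected to enter on the axial trajectory of the half-chair that holds the C2 aryl group pseudo-equatorial (substrate control), should give mainly the 2,4-cis alcohol, and either C4 epimer is acceptable because this centre is erased in step 11.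

Step 11
Reactants: 19 (2S,4S)-5,7-dimethoxy-2-(4-methoxyphenyl)-6-(3-methylbut-2-en-1-yl)chroman-4-ol
Product: 20 (S)-5,7-dimethoxy-2-(4-methoxyphenyl)-6-(3-methylbut-2-en-1-yl)chromane
Conditions: Et3SiH (3 equiv), BF3·OEt2 (1.5 equiv), CH2Cl2, −78 °C
Reagents that add atoms: none
Why: Ionic deoxygenation, in which BF3 ionises the C4 hydroxyl to a cation stabilised by O1 and by the C5 and C7 methoxy groups and triethylsilane delivers hydride at −78 °C, a temperature at which the prenyl alkene and the C2–O1 bond should stay intact.

Compound list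
1 | 3,5-dimethoxyphenol | COc1cc(O)cc(OC)c1 | starting material
2 | (3,5-dimethoxyphenoxy)triisopropylsilane | COc1cc(O[Si](C(C)C)(C(C)C)C(C)C)cc(OC)c1 | intermediate
3 | prenyl bromide (1-bromo-3-methylbut-2-ene) | CC(C)=CCBr | starting material
4 | [2,6-dimethoxy-4-(triisopropylsilyloxy)phenyl]lithium | [Li]c1c(OC)cc(O[Si](C(C)C)(C(C)C)C(C)C)cc1OC | intermediate (not isolated)
5 | [3,5-dimethoxy-4-(3-methylbut-2-en-1-yl)phenoxy]triisopropylsilane | COc1cc(O[Si](C(C)C)(C(C)C)C(C)C)cc(OC)c1CC=C(C)C | intermediate
6 | 3,5-dimethoxy-4-(3-methylbut-2-en-1-yl)phenol | COc1cc(O)cc(OC)c1CC=C(C)C | intermediate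
7 | 3,5-dimethoxy-4-(3-methylbut-2-en-1-yl)phenyl N-isopropylcarbamate | COc1cc(OC(=O)NC(C)C)cc(OC)c1CC=C(C)C | intermediate
8 | 3,5-dimethoxy-4-(3-methylbut-2-en-1-yl)phenyl N-(tert-butyldimethylsilyl)-N-isopropylcarbamate | COc1cc(OC(=O)N(C(C)C)[Si](C)(C)C(C)(C)C)cc(OC)c1CC=C(C)C | intermediate (not isolated)
9 | 2-lithio derivative of 8 (lithium on the ring carbon between the carbamate oxygen and a methoxy group) | COc1cc(OC(=O)N(C(C)C)[Si](C)(C)C(C)(C)C)c([Li])c(OC)c1CC=C(C)C | intermediate (not isolated)
10 | 3,5-dimethoxy-4-(3-methylbut-2-en-1-yl)-2-(trimethylsilyl)phenyl N-(tert-butyldimethylsilyl)-N-isopropylcarbamate | COc1cc(OC(=O)N(C(C)C)[Si](C)(C)C(C)(C)C)c([Si](C)(C)C)c(OC)c1CC=C(C)C | intermediate (not isolated)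
11 | 3,5-dimethoxy-4-(3-methylbut-2-en-1-yl)-2-(trimethylsilyl)phenyl N-isopropylcarbamate | COc1cc(OC(=O)NC(C)C)c([Si](C)(C)C)c(OC)c1CC=C(C)C | intermediate
12 | 3,5-dimethoxy-4-(3-methylbut-2-en-1-yl)-2-(trimethylsilyl)phenol (formed as its phenoxide) | COc1cc(O)c([Si](C)(C)C)c(OC)c1CC=C(C)C | intermediate (not isolated)
13 | 3,5-dimethoxy-4-(3-methylbut-2-en-1-yl)-2-(trimethylsilyl)phenyl trifluoromethanesulfonate | COc1cc(OS(=O)(=O)C(F)(F)F)c([Si](C)(C)C)c(OC)c1CC=C(C)C | intermediate
14 | methyl 3-(4-methoxyphenyl)-3-oxopropanoate | COC(=O)CC(=O)c1ccc(OC)cc1 | starting material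
15 | methyl (S)-3-hydroxy-3-(4-methoxyphenyl)propanoate | COc1ccc([C@@H](O)CC(=O)OC)cc1 | intermediate
16 | methyl (S)-3-(4-methoxyphenyl)-3-(trimethylsilyloxy)propanoate | COc1ccc([C@@H](O[Si](C)(C)C)CC(=O)OC)cc1 | intermediate
17 | 3,5-dimethoxy-4-(3-methylbut-2-en-1-yl)benzyne (triple bond between the former C–OTf and C–Si carbons of 13, that is C8a and C4a) | COC1=CC#CC(OC)=C1CC=C(C)C | intermediate (not isolated)
18 | (S)-5,7-dimethoxy-2-(4-methoxyphenyl)-6-(3-methylbut-2-en-1-yl)chroman-4-one ((S)-5,7,4'-trimethoxy-6-prenylflavanone) | COc1ccc([C@@H]2CC(=O)c3c(cc(OC)c(CC=C(C)C)c3OC)O2)cc1 | intermediate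
19 | (2S,4S)-5,7-dimethoxy-2-(4-methoxyphenyl)-6-(3-methylbut-2-en-1-yl)chroman-4-ol (drawn as the expected 2,4-cis epimer) | COc1ccc([C@@H]2C[C@H](O)c3c(cc(OC)c(CC=C(C)C)c3OC)O2)cc1 | intermediate
20 | (S)-5,7-dimethoxy-2-(4-methoxyphenyl)-6-(3-methylbut-2-en-1-yl)chromane ((S)-5,7,4'-trimethoxy-6-prenylflavan) | COc1ccc([C@@H]2CCc3c(cc(OC)c(CC=C(C)C)c3OC)O2)cc1 | target

Total step count: 11 (steps 1–6 to silyl triflate 13, steps 7–8 to silyl ether 16, steps 9–11 to the target).
Longest linear sequence: 9 steps (steps 1–6, then 9, 10 and 11).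

Steps most likely to fail

First, step 9, the proposed new method. Three things may go wrong:
- The carbanion at C4a may be protonated, by the C3 methylene of its own ester arm or by traces of water, before it acylates, so that only the O1–C8a bond forms.
- The transient alkoxide may undergo retro-aldol cleavage or elimination before it meets the aryne.
- Residual base may open ring C of the product by β-elimination of the phenoxide, with loss of configuration at C2.

The fallback divides the annulation into known operations and sets out from 13 and 15. Aryne 17, released from 13 with KF and 18-crown-6 in THF at −20 °C, should insert into the O–H bond of the free hydroxy ester 15. This is the known O-arylation of aliphatic alcohols by arynes, with the same methoxy-directed regiochemistry and protonation at C4a. It should give methyl (S)-3-[3,5-dimethoxy-4-(3-methylbut-2-en-1-yl)phenoxy]-3-(4-methoxyphenyl)propanoate F1 without touching the stereocentre. Saponification (LiOH, THF/H2O, 0 °C) would give (S)-3-[3,5-dimethoxy-4-(3-methylbut-2-en-1-yl)phenoxy]-3-(4-methoxyphenyl)propanoic acid F2. Oxalyl chloride with catalytic DMF would give (S)-3-[3,5-dimethoxy-4-(3-methylbut-2-en-1-yl)phenoxy]-3-(4-methoxyphenyl)propanoyl chloride F3. Intramolecular Friedel–Crafts acylation (SnCl4, CH2Cl2, −78 °C) at either of the two equivalent positions ortho to the ether oxygen of the symmetric, phloroglucinol-type ring would then close the C4–C4a bond. The fallback comes back to the route at flavanone 18.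

Second, step 5. n-BuLi may deprotonate the doubly activated benzylic and allylic CH2 of the prenyl group in competition with the ring position. The very electron-rich aryl–silicon bond may also be lost by protodesilylation during the acidic work-up.

The fallback sets out from phenol 6 and replaces ring deprotonation by halogen–metal exchange. Bromination with N-bromosuccinimide (CH2Cl2, −78 °C; both open ring positions are equivalent) should give 2-bromo-3,5-dimethoxy-4-(3-methylbut-2-en-1-yl)phenol F4. O-Silylation with (Me3Si)2NH would give [2-bromo-3,5-dimethoxy-4-(3-methylbut-2-en-1-yl)phenoxy]trimethylsilane F5. n-BuLi in THF at −78 °C should effect bromine–lithium exchange to [2,4-dimethoxy-3-(3-methylbut-2-en-1-yl)-6-(trimethylsilyloxy)phenyl]lithium F6. This rearranges by a 1,3-shift of silicon from oxygen to carbon (retro-Brook rearrangement) to the lithium salt of 12, which is triflated in the same flask with (CF3SO2)2O. The fallback comes back to the route at 13 and makes steps 4–6 unnecessary.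

Third, step 11. The Lewis acid may also ionise the C2–O1 bond, a 4-methoxybenzylic aryl ether, which would erode the configuration at C2. The C4 cation may also be intercepted by the prenyl alkene of a second molecule instead of by the silane.

The fallback avoids a cation at C4 and sets out from ketone 18. Condensation with TsNHNH2 (EtOH, 60 °C) should give N'-[(2S)-5,7-dimethoxy-2-(4-methoxyphenyl)-6-(3-methylbut-2-en-1-yl)chroman-4-ylidene]-4-methylbenzenesulfonohydrazide F7. Reduction with catecholborane (CHCl3, 0 °C) and decomposition with NaOAc·3H2O (hydride reduction of a tosylhydrazone, Caglioti reaction) should convert C4 into CH2 with loss of dinitrogen and sulfinate. The fallback comes back to the route at target 20 and also replaces step 10.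

Further compounds
F1 | step 9 | methyl (S)-3-[3,5-dimethoxy-4-(3-methylbut-2-en-1-yl)phenoxy]-3-(4-methoxyphenyl)propanoate | COc1ccc([C@@H](Oc2cc(OC)c(CC=C(C)C)c(OC)c2)CC(=O)OC)cc1
F2 | step 9 | (S)-3-[3,5-dimethoxy-4-(3-methylbut-2-en-1-yl)phenoxy]-3-(4-methoxyphenyl)propanoic acid | COc1ccc([C@@H](Oc2cc(OC)c(CC=C(C)C)c(OC)c2)CC(=O)O)cc1
F3 | step 9 | (S)-3-[3,5-dimethoxy-4-(3-methylbut-2-en-1-yl)phenoxy]-3-(4-methoxyphenyl)propanoyl chloride | COc1ccc([C@@H](Oc2cc(OC)c(CC=C(C)C)c(OC)c2)CC(=O)Cl)cc1
F4 | step 5 | 2-bromo-3,5-dimethoxy-4-(3-methylbut-2-en-1-yl)phenol | COc1cc(O)c(Br)c(OC)c1CC=C(C)C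
F5 | step 5 | [2-bromo-3,5-dimethoxy-4-(3-methylbut-2-en-1-yl)phenoxy]trimethylsilane | COc1cc(O[Si](C)(C)C)c(Br)c(OC)c1CC=C(C)C
F6 | step 5 | [2,4-dimethoxy-3-(3-methylbut-2-en-1-yl)-6-(trimethylsilyloxy)phenyl]lithium | [Li]c1c(O[Si](C)(C)C)cc(OC)c(CC=C(C)C)c1OC
F7 | step 11 | N'-[(2S)-5,7-dimethoxy-2-(4-methoxyphenyl)-6-(3-methylbut-2-en-1-yl)chroman-4-ylidene]-4-methylbenzenesulfonohydrazide | COc1ccc([C@@H]2CC(=NNS(=O)(=O)c3ccc(C)cc3)c3c(cc(OC)c(CC=C(C)C)c3OC)O2)cc1
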